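Readings and results were generated by integration on assumed constants; noise was put on by code.

If every bit of starting material lost became target, the two columns of a run would fall and rise in step. We test that on the north-east run, the very flask asked about, which has enzyme working on starting material and second substrate.

| setting | north-east | west | flask |
|---|---|---|---|
| starting material | 0.10 M | 0.10 M | 0.10 M |
| second substrate | 0.050 M | 0.050 M | 0.0500 M |
| enzyme | 57 µM | 28 µM | 57 µM |
| remark | the very flask that is asked about, followed so far | run made earlier |  |
| time |  |  | 8.0 d |

| run | time / d | target / % | starting material / % |
|---|---|---|---|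
| north-east | 0.500 | 9 | 90 |
| north-east | 1.67 | 17 | 80 |
| north-east | 3.00 | 26 | 72 |
| north-east | 4.00 | 29 | 67 |
| north-east | 6.00 | 31 | 63 |
| north-east | 8.00 | 34 | 57 |
| west | 0.500 | 3 | 91 |
| west | 1.67 | 10 | 90 |
| west | 3.00 | 14 | 83 |
| west | 4.00 | 16 | 82 |
| west | 6.00 | 14 | 77 |
| west | 8.00 | 18 | 74 |

(scatter of a reading: 2 percentage points)

- the volume of additions can be left aside
- a reading or a percentage of target counts all its forms, free or not

- green: at 8.0 d add second substrate, 50.0% of the amount charged, then wait 4.0 d
- red: at 8.0 d add enzyme, 100% of the amount charged, then wait 4.0 d
- blue: at 8.0 d add starting material, 50.0% of the amount charged, then wait 4.0 d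
- ochre: change nothing and wait 4.0 d more

1. target, in percent of the starting material first charged, at 8.0 d
2. the remedy with the largest gain of target, or "none" below 2 percentage points (green / red / blue / ochre / none)
3. target present, in percent of the starting material first charged, after red
4. target present, in percent of the starting material first charged, after blue

The oddity sits late in the north-east run: from 4.00 d to 8.00 d, starting material falls 10 percentage points, yet target rises 5 points. So we reckon one ratio, the keep: target gained per starting material lost, a selectivity taken over a stretch.

up to 4.00 d: keep = 29 points / 33 points = 0.879

4.00 d to 8.00 d: 5 points / 10 points = 0.500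

Readings scatter by 2 points, but the west run drifts the same way, from 0.889 to 0.250. So the late keep reads lower, which we take as starting material leaving by a second way, and the unaccounted part of the north-east run grows from 4 points to 9 points. At the early keep, the north-east run's loss of starting material up to 8.00 d stands as 37.8% target, more than the 34% read, so we do not reckon late target from the early keep.

The forecast gives 34% now, red as best, 47% after red and 35% after blue, on the ground “That points to the enzyme dying”.

The flask gives 30.3%, and red is best, reaching 38.1%; blue gives 27.5%, and waiting changes target by −1.2 points.

    crystals ⇌ target, rate k1*(cs1 - [target]) while solid is left; crystals form when [target] > cs1 (solubility = 34.0 mM, k = 0.140 h⁻¹)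
    ternary complex → enzyme + target (k = 32.0 h⁻¹)
    starting material + enzyme ⇌ starting complex (K = 8.60 M⁻¹, k = 5900 M⁻¹ h⁻¹)
    second substrate + enzyme → spent catalyst (k = 1.10 M⁻¹ h⁻¹)
    starting material + target → side product (k = 0.0190 M⁻¹ h⁻¹)
    second substrate + starting complex ⇌ ternary complex (K = 40.0 M⁻¹, k = 29000 M⁻¹ h⁻¹)

In the flask at 8.00 d, starting material binds enzyme 38 times as fast as it meets target to form side product, counting the forward step alone. Yet 11.2% of the catalyst can still turn over at that time. At the early keep, the 42 points of starting material lost would stand as 37.2% target; the flask holds 30.3% and 12.0% side product, which counts as two.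

In the neighbour charged with 0.025 M of starting material, the early keep on its 41 points lost gives 36.4% of its own charge. That neighbour computes to 37.6% target, with 3.82% side product.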